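**Assumptions (one line each)**
- The SMILES is read as a tiglate ester (E). At C5=C6, C4 is trans to the lactone O, so C4 and C7 are cis within the 10-membered ring.
- C1 (the methyl ketal) is assumed to be set by the bicyclo[6.2.1] ring constraint in the last step.
- (E)-3-Methylpenta-2,4-dien-1-ol, (S)-4-benzyl-3-propionyloxazolidin-2-one, tetronic acid and tigloyl chloride are taken as commercial.

**Retrosynthesis**
1. The target comes from transannular methyl-ketalisation of a 10-membered C1-ketone/C4-tertiary-alcohol (31). This closes the C1–O–C4 bridge last and sets C1.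
2. Compound 31 comes from β-elimination of a C5–O group, which makes the ring-cis γ-alkylidene butenolide inside the ring. The 10-membered carbocycle is closed by a new macrocyclic vinylogous Mukaiyama aldol (C6 silyloxyfuran onto the C5 aldehyde).
3. The open-chain precursor comes from NHK coupling of a 4-bromobutenolide (fragment 17) to the C8 aldehyde, with CBS reduction setting C8. The chain comes from Sharpless-derived C4 carbinol (as RLi) added to an Evans-derived C10 aldehyde.
4. Ring order: butenolide (pre-made), then the 10-membered ring (C5–C6 bond), then C5=C6, then the oxa-bridge.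

---

**Step 1**
Reactants: 1 (S)-4-benzyl-3-propionyloxazolidin-2-one; 2 allyl iodide
Product: 3 (S)-4-benzyl-3-[(R)-2-methylpent-4-enoyl]oxazolidin-2-one
Conditions: NaHMDS, THF, −78 °C; then allyl iodide, −78 → −40 °C
Reagents that add atoms: allyl iodide, C=CCI
Why: Evans enolate alkylation from the face opposite the benzyl group sets C10 (R).

**Step 2**
Reactants: 3
Product: 4 (S)-4-benzyl-3-[(R)-2-methyl-4-oxobutanoyl]oxazolidin-2-one
Conditions: O3, CH2Cl2, −78 °C; then PPh3
Reagents that add atoms: ozone, [O-][O+]=O (becomes the aldehyde O)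
Why: Ozonolysis of the terminal alkene; C10 is untouched.

**Step 3**
Reactants: 4
Product: 5 (S)-4-benzyl-3-[(R)-4,4-dimethoxy-2-methylbutanoyl]oxazolidin-2-one
Conditions: HC(OMe)3, MeOH, TsOH·H2O (cat.), rt
Reagents that add atoms: trimethyl orthoformate, COC(OC)OC; methanol, CO
Why: Dimethyl acetal formation masks C8 so the later vinyl group (C5=C6) can be cleaved selectively.

**Step 4**
Reactants: 5
Product: 6 (R)-4,4-dimethoxy-2-methylbutan-1-ol (the auxiliary is recovered)
Conditions: LiBH4, MeOH (1.2 equiv), Et2O, 0 °C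
Reagents that add atoms: none
Why: Reductive cleavage of the N-acyl oxazolidinone; the acetal is base-stable.

**Step 5**
Reactants: 6
Product: 7 (R)-4,4-dimethoxy-2-methylbutanal (C1 aldehyde)
Conditions: Dess–Martin periodinane, NaHCO3, CH2Cl2, 0 °C → rt; use crude
Reagents that add atoms: none
Why: Mild oxidation that avoids epimerising the α-stereocentre C10.

**Step 6**
Reactants: 8 (E)-3-methylpenta-2,4-dien-1-ol
Product: 9 (2S,3S)-2,3-epoxy-3-methylpent-4-en-1-ol
Conditions: Ti(OiPr)4, L-(+)-DET, TBHP, 4 Å MS, CH2Cl2, −20 °C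
Reagents that add atoms: tert-butyl hydroperoxide, CC(C)(C)OO (epoxide O)
Why: Sharpless asymmetric epoxidation of the allylic alkene only; this fixes what becomes C4 (R).

**Step 7**
Reactants: 9
Product: 10 (R)-3-methylpent-4-ene-1,3-diol
Conditions: Red-Al, THF, 0 °C → rt
Reagents that add atoms: none
Why: Alkoxide-directed hydride delivery to C2 opens the epoxide. The tertiary carbinol (C4) is not touched, so it keeps its configuration.

**Step 8**
Reactants: 10
Product: 11 (R)-5-iodo-3-methylpent-1-en-3-ol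
Conditions: I2, PPh3, imidazole, CH2Cl2, 0 °C
Reagents that add atoms: iodine, II
Why: Appel iodination, selective for the primary alcohol over the tertiary one.

**Step 9**
Reactants: 11
Product: 12 (R)-tert-butyl[(5-iodo-3-methylpent-1-en-3-yl)oxy]dimethylsilane
Conditions: TBSOTf, 2,6-lutidine, CH2Cl2, −78 → 0 °C
Reagents that add atoms: TBSOTf, CC(C)(C)[Si](C)(C)OS(=O)(=O)C(F)(F)F
Why: Silylation of the tertiary alcohol, so the organolithium can be made in the next coupling.

**Step 10**
Reactants: 13 tetronic acid (4-hydroxyfuran-2(5H)-one)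
Product: 14 4-hydroxy-3-methylfuran-2(5H)-one
Conditions: (CH2O)n, Hantzsch ester, EtOH, 60 °C
Reagents that add atoms: paraformaldehyde, C=O (gives the CH3)
Why: Reductive Knoevenagel alkylation at C3 of the 1,3-dicarbonyl.

**Step 11**
Reactants: 14
Product: 15 4-bromo-3-methylfuran-2(5H)-one
Conditions: (COBr)2, DMF (cat.), CH2Cl2, 0 °C → rt
Reagents that add atoms: oxalyl bromide, O=C(Br)C(=O)Br
Why: Vinylogous acid to vinyl bromide (Vilsmeier-type).

**Step 12**
Reactants: 15
Product: 16 4-bromo-3-(bromomethyl)furan-2(5H)-one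
Conditions: NBS, (PhCO2)2 (cat.), PhCF3, 85 °C
Reagents that add atoms: NBS, O=C1CCC(=O)N1Br
Why: Wohl–Ziegler bromination of the α-methyl group.

**Step 13**
Reactants: 16
Product: 17 (4-bromo-5-oxo-2,5-dihydrofuran-3-yl)methyl acetate
Conditions: AgOAc, MeCN, rt
Reagents that add atoms: silver acetate, CC(=O)O[Ag]
Why: SN2 displacement of the allylic bromide; the vinyl bromide survives.

**Step 14**
Reactants: 12; 7
Product: 18 (3R,7R)-1,1-dimethoxy-3,7-dimethyl-7-(TBSO)non-8-en-4-ol (C1 epimer mixture)
Conditions: t-BuLi (2.1 equiv), Et2O, −78 °C (Li–I exchange); then 7, −78 °C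
Reagents that add atoms: none
Why: Organolithium addition to the aldehyde forms the C1–C2 bond. The C1 carbinol stereocentre is irrelevant because it is oxidised later; C4 and C10 are untouched.

**Step 15**
Reactants: 18
Product: 19 the C1-TBS ether (bis-TBS, acetal intact)
Conditions: TBSCl, imidazole, DMAP, DMF, 40 °C
Reagents that add atoms: TBSCl, CC(C)(C)[Si](C)(C)Cl
Why: Silylation under non-acidic conditions so the dimethyl acetal survives.

**Step 16**
Reactants: 19
Product: 20 (3R,7R)-4,7-bis(TBSO)-3,7-dimethylnon-8-enal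
Conditions: TESOTf, 2,4,6-collidine, CH2Cl2, 0 °C; then H2O
Reagents that add atoms: water, O (becomes the aldehyde O)
Why: Fujioka collidinium-salt hydrolysis of the acetal, which leaves the silyl ethers and the alkene intact.

**Step 17**
Reactants: 20; 17
Product: 21 C8 carbinol: butenolide C7 bonded to C8H(OH)–C9H2–C10H(Me)–C1H(OTBS)–C2H2–C3H2–C4(Me)(OTBS)–CH=CH2 (C8 and C1 epimer mixtures)
Conditions: CrCl2 (5 equiv), NiCl2 (cat.), DMF, rt
Reagents that add atoms: none
Why: Nozaki–Hiyama–Kishi coupling of the vinyl bromide with the unhindered aldehyde forms the C7–C8 bond. C8 is reset in steps 18–19.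

**Step 18**
Reactants: 21
Product: 22 C8 ketone
Conditions: Dess–Martin periodinane, NaHCO3, CH2Cl2, rt
Reagents that add atoms: none
Why: Oxidation removes the uncontrolled C8 stereocentre.

**Step 19**
Reactants: 22
Product: 23 (8S)-alcohol
Conditions: (R)-Me-CBS (20 mol%), catecholborane, toluene, −78 °C
Reagents that add atoms: none
Why: Corey–Bakshi–Shibata reduction gives catalyst-controlled C8 (S); catecholborane avoids hydroboration of the vinyl group.

**Step 20**
Reactants: 23; 24 tigloyl chloride
Product: 25 the C8 tiglate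
Conditions: DMAP, Et3N, CH2Cl2, 0 °C → rt
Reagents that add atoms: tigloyl chloride, C/C=C(\C)C(=O)Cl
Why: Acylation keeps the E geometry of the tiglate; the C8 configuration is retained.

**Step 21**
Reactants: 25
Product: 26 C5 aldehyde (α-silyloxy, on the quaternary C4)
Conditions: OsO4 (5 mol%), NaIO4, 2,6-lutidine, dioxane/H2O 3:1, rt
Reagents that add atoms: sodium periodate, [Na+].[O-]I(=O)(=O)=O (oxygen source for the aldehyde)
Why: Lemieux–Johnson cleavage of the terminal vinyl group; the tiglate and the tetrasubstituted butenolide alkene are far less reactive.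

**Step 22**
Reactants: 26
Product: 27 10-membered macrocycle with C5–OTES and C6–H; C5, C6 and C1 are diastereomeric mixtures that converge later
Conditions: TESOTf, Et3N, CH2Cl2, syringe-pump addition to 0.002 M, −78 → −20 °C
Reagents that add atoms: TESOTf, CC[Si](CC)(CC)OS(=O)(=O)C(F)(F)F
Why: Proposed new method: TESOTf/Et3N converts the butenolide to a 3,4-disubstituted 2-triethylsilyloxyfuran whose C6 (γ) carbon attacks the silyl-triflate-activated, α-H-free C5 aldehyde through an open transition state, closing the 10-membered ring; this is a macrocyclic (10-ring) vinylogous Mukaiyama aldol that has no precedent. The closest known reaction is the intermolecular Mukaiyama vinylogous aldol of 2-silyloxyfurans and its 5–7-membered intramolecular versions. C5 and C6 stereochemistry is irrelevant because both centres are destroyed in step 24.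

**Step 23**
Reactants: 27
Product: 28 C5 alcohol (both TBS ethers retained)
Conditions: HF·pyridine, pyridine, THF, 0 °C
Reagents that add atoms: none
Why: The secondary TES ether is removed selectively in the presence of the TBS ethers.

**Step 24**
Reactants: 28
Product: 29 C5=C6 alkylidene butenolide (C1- and C4-TBS retained)
Conditions: MsCl, Et3N, CH2Cl2, −20 → 0 °C; then DBU, 0 °C
Reagents that add atoms: none
Why: Mesylation followed by E1cB elimination through the acidic γ-H (C6–H) of the butenolide. The 10-ring requires C4 to be cis to C7, which gives the target (E-by-CIP) ring-cis alkene, and the silylated C4–O prevents epoxide formation.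

**Step 25**
Reactants: 29
Product: 30 C1,C4-diol
Conditions: HF·pyridine, THF, 45 °C
Reagents that add atoms: none
Why: Removes both TBS groups without touching the acetate or the tiglate.

**Step 26**
Reactants: 30
Product: 31 C1 ketone (C4 tertiary alcohol free)
Conditions: Dess–Martin periodinane, NaHCO3, CH2Cl2, rt
Reagents that add atoms: none
Why: Only the secondary alcohol (C1) is oxidised; the tertiary C4–OH is unaffected.

**Step 27**
Reactants: 31
Product: 32 Vernolide-B
Conditions: HC(OMe)3, MeOH, CSA (cat.), CH2Cl2, 0 °C → rt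
Reagents that add atoms: methanol, CO
Why: Acid-catalysed transannular ketalisation by C4–OH onto the C1 ketone, then methyl ketal formation. C1 configuration is fixed by the bicyclo[6.2.1] geometry (known acid-catalysed ketalisation type), and C4–O bond formation is retentive.

---

**Compound list**

| # | Name | SMILES | Role |
|---|---|---|---|
| 1 | (S)-4-benzyl-3-propionyloxazolidin-2-one | CCC(=O)N1C(=O)OC[C@@H]1Cc1ccccc1 | starting material |
| 2 | allyl iodide | C=CCI | starting material |
| 3 | (S)-4-benzyl-3-[(R)-2-methylpent-4-enoyl]oxazolidin-2-one | C=CC[C@@H](C)C(=O)N1C(=O)OC[C@@H]1Cc1ccccc1 | intermediate |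
| 4 | (S)-4-benzyl-3-[(R)-2-methyl-4-oxobutanoyl]oxazolidin-2-one | O=CC[C@@H](C)C(=O)N1C(=O)OC[C@@H]1Cc1ccccc1 | intermediate |
| 5 | (S)-4-benzyl-3-[(R)-4,4-dimethoxy-2-methylbutanoyl]oxazolidin-2-one | COC(OC)C[C@@H](C)C(=O)N1C(=O)OC[C@@H]1Cc1ccccc1 | intermediate |
| 6 | (R)-4,4-dimethoxy-2-methylbutan-1-ol | COC(OC)C[C@@H](C)CO | intermediate |
| 7 | (R)-4,4-dimethoxy-2-methylbutanal | COC(OC)C[C@@H](C)C=O | intermediate |
| 8 | (E)-3-methylpenta-2,4-dien-1-ol | C=C/C(C)=C/CO | starting material |
| 9 | (2S,3S)-2,3-epoxy-3-methylpent-4-en-1-ol | OC[C@@H]1O[C@@]1(C)C=C | intermediate |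
| 10 | (R)-3-methylpent-4-ene-1,3-diol | C=C[C@](C)(O)CCO | intermediate |
| 11 | (R)-5-iodo-3-methylpent-1-en-3-ol | C=C[C@](C)(O)CCI | intermediate |
| 12 | (R)-TBS ether of 11 | C=C[C@](C)(O[Si](C)(C)C(C)(C)C)CCI | intermediate |
| 13 | tetronic acid | OC1=CC(=O)OC1 | starting material |
| 14 | 4-hydroxy-3-methylfuran-2(5H)-one | CC1=C(O)COC1=O | intermediate |
| 15 | 4-bromo-3-methylfuran-2(5H)-one | CC1=C(Br)COC1=O | intermediate |
| 16 | 4-bromo-3-(bromomethyl)furan-2(5H)-one | BrCC1=C(Br)COC1=O | intermediate |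
| 17 | (4-bromo-5-oxo-2,5-dihydrofuran-3-yl)methyl acetate | CC(=O)OCC1=C(Br)COC1=O | intermediate |
| 18 | C1 alcohol (C1 epimers) | COC(OC)C[C@@H](C)C(O)CC[C@@](C)(O[Si](C)(C)C(C)(C)C)C=C | intermediate |
| 19 | C1-TBS ether | COC(OC)C[C@@H](C)C(O[Si](C)(C)C(C)(C)C)CC[C@@](C)(O[Si](C)(C)C(C)(C)C)C=C | intermediate |
| 20 | C8 aldehyde | O=CC[C@@H](C)C(O[Si](C)(C)C(C)(C)C)CC[C@@](C)(O[Si](C)(C)C(C)(C)C)C=C | intermediate |
| 21 | NHK adduct (C8 epimers) | CC(=O)OCC1=C(C(O)C[C@@H](C)C(O[Si](C)(C)C(C)(C)C)CC[C@@](C)(O[Si](C)(C)C(C)(C)C)C=C)COC1=O | intermediate |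
| 22 | C8 ketone | CC(=O)OCC1=C(C(=O)C[C@@H](C)C(O[Si](C)(C)C(C)(C)C)CC[C@@](C)(O[Si](C)(C)C(C)(C)C)C=C)COC1=O | intermediate |
| 23 | (8S)-alcohol | CC(=O)OCC1=C([C@@H](O)C[C@@H](C)C(O[Si](C)(C)C(C)(C)C)CC[C@@](C)(O[Si](C)(C)C(C)(C)C)C=C)COC1=O | intermediate |
| 24 | tigloyl chloride | C/C=C(\C)C(=O)Cl | starting material |
| 25 | C8 tiglate | CC(=O)OCC1=C([C@@H](OC(=O)/C(C)=C/C)C[C@@H](C)C(O[Si](C)(C)C(C)(C)C)CC[C@@](C)(O[Si](C)(C)C(C)(C)C)C=C)COC1=O | intermediate |
| 26 | C5 aldehyde | CC(=O)OCC1=C([C@@H](OC(=O)/C(C)=C/C)C[C@@H](C)C(O[Si](C)(C)C(C)(C)C)CC[C@@](C)(O[Si](C)(C)C(C)(C)C)C=O)COC1=O | intermediate |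
| 27 | macro-aldol silyl ether | CC(=O)OCC1=C2[C@@H](OC(=O)/C(C)=C/C)C[C@@H](C)C(O[Si](C)(C)C(C)(C)C)CC[C@@](C)(O[Si](C)(C)C(C)(C)C)C(O[Si](CC)(CC)CC)C2OC1=O | intermediate |
| 28 | C5 alcohol | CC(=O)OCC1=C2[C@@H](OC(=O)/C(C)=C/C)C[C@@H](C)C(O[Si](C)(C)C(C)(C)C)CC[C@@](C)(O[Si](C)(C)C(C)(C)C)C(O)C2OC1=O | intermediate |
| 29 | ring-cis alkylidene butenolide | CC(=O)OCC1=C2[C@@H](OC(=O)/C(C)=C/C)C[C@@H](C)C(O[Si](C)(C)C(C)(C)C)CC[C@@](C)(O[Si](C)(C)C(C)(C)C)/C=C2/OC1=O | intermediate |
| 30 | C1,C4-diol | CC(=O)OCC1=C2[C@@H](OC(=O)/C(C)=C/C)C[C@@H](C)C(O)CC[C@@](C)(O)/C=C2/OC1=O | intermediate |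
| 31 | C1 keto-alcohol | CC(=O)OCC1=C2[C@@H](OC(=O)/C(C)=C/C)C[C@@H](C)C(=O)CC[C@@](C)(O)/C=C2/OC1=O | intermediate |
| 32 | Vernolide-B | C/C=C(\C)C(=O)O[C@H]1C[C@@H](C)[C@]2(OC)CC[C@](C)(/C=C3/OC(=O)C(COC(C)=O)=C31)O2 | target |

---

**Total steps:** 27.
**Longest linear sequence:** 19 steps (1 → 3 → 4 → 5 → 6 → 7 → 18 → 19 → 20 → 21 → 22 → 23 → 25 → 26 → 27 → 28 → 29 → 30 → 31 → 32 by compound number, i.e. steps 1–5 then 14–27).

**Three steps most likely to fail**
1. **Step 22 (proposed new macro-vinylogous Mukaiyama aldol).** The 10-membered closure onto a hindered α-quaternary aldehyde may oligomerise or give γ/α-regiochemistry problems.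
   Fallback with known chemistry: put a C6 diethyl phosphonate on the butenolide fragment (from the γ-bromobutenolide by Arbuzov) and close the ring by Masamune–Roush macro-Horner–Wadsworth–Emmons olefination onto the C5 aldehyde, then I2/hv equilibration if needed.
2. **Step 24 (β-elimination).** The 5,6-alkene may form with the wrong geometry, the C13 acetate may be lost, or epoxide formation may compete.
   Fallback: reverse the order. Acetylate C5–OH after step 23, then do steps 25–27 (desilylation, oxidation, ketalisation), and only then eliminate C5–OAc with DBU in the rigid oxa-bridged bicycle, where C4–O is already a THF ether.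
3. **Step 19 (CBS reduction).** The facial selectivity for this hindered, unusual ketone is uncertain.
   Fallback: reduce with NaBH4/CeCl3, separate the C8 epimers, and invert the unwanted (8R) epimer by Mitsunobu with tiglic acid, which also installs the tiglate.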